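**Plan**

1. Cuts: the triene at C12–C13 (Suzuki) and C11=C12 (boron–Wittig on a C7 acetyl group, the former isopropenyl of carvone); C4=C15 from a C4 ketone; C1–Br and C5–OH from an oxetane whose oxygen bridges C1 and C5.
2. The oxetane (bonds C5–C10 and O–C1) is cut by a retro-Paternò–Büchi to a cyclodec-5-enone, and that by a retro-oxy-Cope and a retro-vinylation to (R)-carvone.
3. Forward: ring B of carvone is expanded to a ten-membered ring; one photochemical step then re-forms C5–C10 across it, closing ring A, ring B and the oxetane together; bromide opens the strained ether.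
4. Enabling feature: Br–C1 and HO–C5 both sit on carbons bonded to the quaternary fusion atom C10 (a 1,3-bromohydrin spanning the A/B fusion bond C5–C10), which is the retron of an oxetane O–C1–C10–C5, i.e. a C5 ketone facing a C1=C10 alkene 1,6 across a ten-membered ring.
5. Stereochemistry: C7 is the only centre taken from (R)-carvone; C1, C5 and C10 are set in the photocycloaddition by ring constraints relative to C7; C1 is then inverted by bromide (α-O to β-Br); the (E,E)-triene comes from a stereoselective boron–Wittig and a stereoretentive Suzuki coupling.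

Key step: step 5

Remark: ring atoms carry the eudesmane numbers of the target (C1–C5 and C10 = ring A, C5–C10 = ring B, C14 = angular methyl, C15 = exocyclic CH2, C11 = side-chain carbon on C7); the C4 centre made in step 3 is carried as both epimers (unspecified in the SMILES) until it becomes sp2 in step 9.

**Route**

Step 1
Reactants: 1 (R)-(−)-carvone
Product: 3 (2S,5R)-2-chloro-2-methyl-5-(prop-1-en-2-yl)cyclohexan-1-one, via lithium enolate 2 (not isolated)
Conditions: L-Selectride (1.05 equiv), THF, −78 °C; then NCS, −78 → 0 °C; aq. NH4Cl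
Reagents that add atoms: N-chlorosuccinimide, O=C1CCC(=O)N1Cl
Why: Conjugate hydride reduction of the enone gives the regiodefined tetrasubstituted enolate, and enolate α-chlorination puts the halogen on the methyl-bearing carbon (axial attack, Cl cis to isopropenyl expected); either epimer serves because this centre becomes sp2 in step 3.

Step 2
Reactants: 3 (2S,5R)-2-chloro-2-methyl-5-(prop-1-en-2-yl)cyclohexan-1-one
Product: 6 (1R,2S,5R)-1,2-diethenyl-2-methyl-5-(prop-1-en-2-yl)cyclohexan-1-ol, via chlorohydrin magnesium alkoxide 4 (not isolated), via vinyl ketone 5 (not isolated)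
Conditions: CH2=CHMgBr (3.2 equiv), THF, −20 → 50 °C; aq. NH4Cl
Reagents that add atoms: vinylmagnesium bromide, C=C[Mg]Br
Why: The Grignard reagent adds to the carbonyl anti to C–Cl, the halohydrin alkoxide undergoes the known semipinacol 1,2-vinyl shift with inversion at the chloride-bearing carbon to give the α-vinyl ketone, and a second equivalent adds to that ketone; the carbinol configuration is not critical because both epimers are 1,5-dien-3-ols.

Step 3
Reactants: 6 (1R,2S,5R)-1,2-diethenyl-2-methyl-5-(prop-1-en-2-yl)cyclohexan-1-ol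
Product: 9 (5E,9R)-2-hydroxy-6-methyl-9-(prop-1-en-2-yl)cyclodec-5-en-1-one, via potassium alkoxide 7 (not isolated), via potassium enolate 8 (not isolated)
Conditions: KHMDS (1.1 equiv), 18-crown-6, THF, 0 → 25 °C; then 2-(phenylsulfonyl)-3-phenyloxaziridine, −78 °C; aq. NH4Cl
Reagents that add atoms: 2-(phenylsulfonyl)-3-phenyloxaziridine, O=S(=O)(N1OC1c1ccccc1)c1ccccc1
Why: Anionic oxy-Cope rearrangement (alkoxide-accelerated [3,3] shift through a chair with the ring bonds pseudo-equatorial) expands the ring to the (E)-cyclodec-5-enone enolate, which is regiospecific towards C4 and is hydroxylated there in situ (enolate α-hydroxylation); C4 forms unselectively and is erased in step 9, C7 is untouched.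

Step 4
Reactants: 9 (5E,9R)-2-hydroxy-6-methyl-9-(prop-1-en-2-yl)cyclodec-5-en-1-one
Product: 10 (5E,9R)-2-[(tert-butyldimethylsilyl)oxy]-6-methyl-9-(prop-1-en-2-yl)cyclodec-5-en-1-one
Conditions: TBSCl, imidazole, DMF, 25 °C
Reagents that add atoms: tert-butyldimethylsilyl chloride, C[Si](C)(Cl)C(C)(C)C
Why: Standard silylation of the secondary α-hydroxyl removes the acyloin O–H, which would favour Norrish type I cleavage in step 5 and consume the amide base in step 7; no stereocentre changes.

Step 5
Reactants: 10 (5E,9R)-2-[(tert-butyldimethylsilyl)oxy]-6-methyl-9-(prop-1-en-2-yl)cyclodec-5-en-1-one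
Product: 11 oxetane 4-(TBSO)-1α,5α-epoxy-15-nor-eudesm-11-ene (10-[(tert-butyldimethylsilyl)oxy]-6-methyl-3-(prop-1-en-2-yl)-11-oxatricyclo[5.3.1.0(1,6)]undecane)
Conditions: hν (300 nm, Pyrex), degassed MeCN (5 mM), 15 °C
Reagents that add atoms: none
Why: n→π* excitation of the C5 ketone gives an excited carbonyl whose oxygen adds to the less substituted carbon (C1) of the C1=C10 alkene held across the ten-membered ring, and the resulting 1,4-biradical (tertiary C10, oxygen-bearing C5) collapses to the C5–C10 bond. The closest known reaction type is the intramolecular (transannular) Paternò–Büchi reaction of unsaturated ketones. Three rings close at once: the oxetane (O–C1 first, then C5–C10 by radical recombination) and, through that transannular 1,6 C–C bond, six-membered rings A and B. The single oxygen bridge forces the C1 and C5 oxygens onto one face, and C10 is fixed because ring B can only be cis-fused to the four-membered ring, which places the methyl group anti to the C5 oxygen (the trans-decalin relationship); the absolute sense of all three follows from C7, whose isopropenyl group stays pseudo-equatorial on chair-like ring B. The step needs O–C bonding at C1 and not C10 (secured by the tertiary radical at C10 and the 1,6 geometry) and reaction with the ring alkene in preference to the isopropenyl group or Norrish cleavage (the ring alkene is in van der Waals contact with the carbonyl, whereas the side-chain alkene could only give a strained crossed oxetane). Alkene geometry is not critical because the biradical erases it.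

Step 6
Reactants: 11 oxetane 4-(TBSO)-1α,5α-epoxy-15-nor-eudesm-11-ene
Product: 12 7β-acetyl oxetane (4-(TBSO)-1α,5α-epoxy-12,15-dinor-eudesman-11-one)
Conditions: O3, CH2Cl2/MeOH, −78 °C; then Me2S, −78 → 25 °C
Reagents that add atoms: ozone, [O-][O+]=O
Why: Ozonolysis (Criegee mechanism, reductive work-up) of the only remaining C=C bond gives the methyl ketone; the oxetane and silyl ether are inert to ozone at −78 °C and no stereocentre is affected.

Step 7
Reactants: 12 7β-acetyl oxetane
Product: 13 alkenyl boronate (4-(TBSO)-oxetane bearing 7β-[(E)-1-(4,4,5,5-tetramethyl-1,3,2-dioxaborolan-2-yl)prop-1-en-2-yl])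
Conditions: CH2(Bpin)2 (1.5 equiv), LiTMP (1.4 equiv), THF, 0 °C; then 12, −78 → 25 °C
Reagents that add atoms: bis(4,4,5,5-tetramethyl-1,3,2-dioxaborolan-2-yl)methane, C(B1OC(C)(C)C(C)(C)O1)B1OC(C)(C)C(C)(C)O1
Why: Boron–Wittig olefination: the lithiated geminal bis(boronate) adds to the methyl ketone and syn-eliminates lithium pinacolborate, leaving the remaining boryl group trans to the bulky ring substituent, so the (E)-trisubstituted alkenyl boronate is expected; oxetane and silyl ether are base-stable.

Step 8
Reactants: 13 alkenyl boronate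
Product: 14 C4 alcohol of 13 (4-hydroxy oxetane boronate)
Conditions: TBAF, AcOH (1:1), THF, 25 °C
Reagents that add atoms: none
Why: Fluoride-mediated desilylation, buffered with acetic acid to spare the boronate, frees the C4 hydroxyl; the oxetane is stable to fluoride.

Step 9
Reactants: 14 C4 alcohol
Product: 15 keto-oxetane (1α,5α-epoxy-15-nor-eudesman-4-one bearing the 7β-(E)-borylpropenyl group)
Conditions: Dess–Martin periodinane, NaHCO3, CH2Cl2, 0 → 25 °C
Reagents that add atoms: none
Why: Buffered Dess–Martin oxidation of the secondary alcohol; the C4 epimers converge and the ketone now flanks the tertiary oxetane carbon C5.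

Step 10
Reactants: 15 keto-oxetane
Product: 16 1β-bromo-5α-(trimethylsilyloxy)-15-nor-eudesman-4-one bearing the 7β-(E)-borylpropenyl group
Conditions: TMSBr (1.5 equiv), 2,6-di-tert-butyl-4-methylpyridine (0.2 equiv), CH2Cl2, −40 → 0 °C
Reagents that add atoms: bromotrimethylsilane, C[Si](C)(C)Br
Why: Strain-driven SN2 opening of the O-silylated oxetane by bromide at C1 with inversion (α-O to equatorial β-Br), the known TMSBr cleavage of oxetanes; the C4 carbonyl suppresses heterolysis of the tertiary C5–O bond, the four-membered ring holds C5 eclipsed with the leaving oxygen so that no substituent of C10 lies anti to it (open backside, no Wagner–Meerwein alignment, as in the easy opening of 3,3-disubstituted oxetanes), and the tertiary oxygen emerges as its TMS ether.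

Step 11
Reactants: 16 1β-bromo-5α-(trimethylsilyloxy) 4-ketone
Product: 18 1β-bromo-7β-[(E)-1-(pinacolboryl)prop-1-en-2-yl]eudesm-4(15)-en-5α-ol, via methylene trimethylsilyl ether 17 (not isolated)
Conditions: Tebbe reagent (2 equiv), pyridine (cat.), THF, −40 → 0 °C; then K2CO3, MeOH, 0 °C
Reagents that add atoms: Tebbe reagent (written as its two halves), C=[Ti](C1C=CC=C1)C1C=CC=C1.C[Al](C)Cl
Why: Titanium-methylidene (Tebbe) methylenation converts the hindered, enolisable α-silyloxy ketone into the exocyclic C4=C15 alkene without base, sparing the secondary bromide and the boronate, and mild methanolysis then removes the tertiary TMS ether; no stereocentre is touched.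

Step 12
Reactants: 19 2-methylbut-1-en-3-yne
Product: 21 (E)-1-iodo-3-methylbuta-1,3-diene, via dienylzirconocene chloride 20 (not isolated)
Conditions: Cp2Zr(H)Cl (1.1 equiv), THF, 25 °C; then I2, 0 °C (used as a THF solution)
Reagents that add atoms: iodine, II
Why: Syn hydrozirconation of the terminal alkyne (Zr at the terminus; the 1,1-disubstituted alkene reacts more slowly) followed by iodinolysis with retention gives the (E)-dienyl iodide.

Step 13
Reactants: 18 1β-bromo-7β-[(E)-1-(pinacolboryl)prop-1-en-2-yl]eudesm-4(15)-en-5α-ol; 21 (E)-1-iodo-3-methylbuta-1,3-diene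
Product: 22 (1R,4aR,6R,8aR)-1-bromo-8a-methyl-4-methylidene-6-[(2E,4E)-6-methylhepta-2,4,6-trien-2-yl]decahydronaphthalen-4a-ol (CNP0385268.1)
Conditions: Pd(dppf)Cl2 (5 mol%), K3PO4 (3 equiv), THF/H2O, 25 °C
Reagents that add atoms: none
Why: Suzuki–Miyaura coupling proceeds with retention at both sp2 carbons to give the (E,E)-triene; Pd(0)/dppf should not insert into the unactivated secondary C–Br bond at room temperature and the weak aqueous base leaves the γ-bromo alcohol intact.

**Compound list**

1 | (R)-(−)-carvone | O=C1C(C)=CC[C@@H](C(C)=C)C1 | starting material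
2 | lithium (5R)-2-methyl-5-(prop-1-en-2-yl)cyclohex-1-en-1-olate | [Li+].[O-]C1=C(C)CC[C@@H](C(C)=C)C1 | intermediate
3 | (2S,5R)-2-chloro-2-methyl-5-(prop-1-en-2-yl)cyclohexan-1-one | O=C1[C@@](C)(Cl)CC[C@@H](C(C)=C)C1 | intermediate
4 | bromomagnesium (1S,2S,5R)-2-chloro-1-ethenyl-2-methyl-5-(prop-1-en-2-yl)cyclohexan-1-olate | Br[Mg]O[C@@]1(C=C)[C@@](C)(Cl)CC[C@@H](C(C)=C)C1 | intermediate
5 | (2S,5R)-2-ethenyl-2-methyl-5-(prop-1-en-2-yl)cyclohexan-1-one | O=C1[C@](C)(C=C)CC[C@@H](C(C)=C)C1 | intermediate
6 | (1R,2S,5R)-1,2-diethenyl-2-methyl-5-(prop-1-en-2-yl)cyclohexan-1-ol | O[C@]1(C=C)[C@](C)(C=C)CC[C@@H](C(C)=C)C1 | intermediate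
7 | potassium (1R,2S,5R)-1,2-diethenyl-2-methyl-5-(prop-1-en-2-yl)cyclohexan-1-olate | [K+].[O-][C@]1(C=C)[C@](C)(C=C)CC[C@@H](C(C)=C)C1 | intermediate
8 | potassium (1Z,5E,9R)-6-methyl-9-(prop-1-en-2-yl)cyclodeca-1,5-dien-1-olate | [K+].[O-]/C1=C\CC/C=C(\C)CC[C@@H](C(C)=C)C1 | intermediate
9 | (5E,9R)-2-hydroxy-6-methyl-9-(prop-1-en-2-yl)cyclodec-5-en-1-one (C2 epimers) | O=C1C(O)CC/C=C(\C)CC[C@@H](C(C)=C)C1 | intermediate
10 | (5E,9R)-2-[(tert-butyldimethylsilyl)oxy]-6-methyl-9-(prop-1-en-2-yl)cyclodec-5-en-1-one | O=C1C(O[Si](C)(C)C(C)(C)C)CC/C=C(\C)CC[C@@H](C(C)=C)C1 | intermediate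
11 | oxetane: 4-(TBSO)-1α,5α-epoxy-15-nor-eudesm-11-ene (10β-Me, 7β-isopropenyl) | C[C@@]12CC[C@@H](C(C)=C)C[C@@]1(O3)C(O[Si](C)(C)C(C)(C)C)CC[C@@H]23 | intermediate
12 | 7β-acetyl oxetane: 4-(TBSO)-1α,5α-epoxy-12,15-dinor-eudesman-11-one | C[C@@]12CC[C@@H](C(C)=O)C[C@@]1(O3)C(O[Si](C)(C)C(C)(C)C)CC[C@@H]23 | intermediate
13 | 4-(TBSO) oxetane with 7β-[(E)-1-(pinacolboryl)prop-1-en-2-yl] | C[C@@]12CC[C@@H](/C(C)=C/B4OC(C)(C)C(C)(C)O4)C[C@@]1(O3)C(O[Si](C)(C)C(C)(C)C)CC[C@@H]23 | intermediate
14 | 4-hydroxy oxetane with 7β-[(E)-1-(pinacolboryl)prop-1-en-2-yl] | C[C@@]12CC[C@@H](/C(C)=C/B4OC(C)(C)C(C)(C)O4)C[C@@]1(O3)C(O)CC[C@@H]23 | intermediate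
15 | keto-oxetane: 1α,5α-epoxy-15-nor-eudesman-4-one with 7β-[(E)-1-(pinacolboryl)prop-1-en-2-yl] | C[C@@]12CC[C@@H](/C(C)=C/B4OC(C)(C)C(C)(C)O4)C[C@@]1(O3)C(=O)CC[C@@H]23 | intermediate
16 | 1β-bromo-5α-(trimethylsilyloxy)-15-nor-eudesman-4-one with 7β-[(E)-1-(pinacolboryl)prop-1-en-2-yl] | C[C@@]12CC[C@@H](/C(C)=C/B4OC(C)(C)C(C)(C)O4)C[C@@]1(O[Si](C)(C)C)C(=O)CC[C@H]2Br | intermediate
17 | 5-O-trimethylsilyl ether of 18 | C[C@@]12CC[C@@H](/C(C)=C/B4OC(C)(C)C(C)(C)O4)C[C@@]1(O[Si](C)(C)C)C(=C)CC[C@H]2Br | intermediate
18 | 1β-bromo-7β-[(E)-1-(pinacolboryl)prop-1-en-2-yl]eudesm-4(15)-en-5α-ol | C[C@@]12CC[C@@H](/C(C)=C/B4OC(C)(C)C(C)(C)O4)C[C@@]1(O)C(=C)CC[C@H]2Br | intermediate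
19 | 2-methylbut-1-en-3-yne | C=C(C)C#C | starting material
20 | chloro[(E)-3-methylbuta-1,3-dienyl]zirconocene | C=C(C)/C=C/[Zr](Cl)(C1C=CC=C1)C1C=CC=C1 | intermediate
21 | (E)-1-iodo-3-methylbuta-1,3-diene | C=C(C)/C=C/I | intermediate
22 | (1R,4aR,6R,8aR)-1-bromo-8a-methyl-4-methylidene-6-[(2E,4E)-6-methylhepta-2,4,6-trien-2-yl]decahydronaphthalen-4a-ol | C=C(C)/C=C/C=C(\C)[C@@H]1CC[C@@]2(C)[C@H](Br)CCC(=C)[C@]2(O)C1 | target

**Step count and risks**

Total steps: 13. Longest linear sequence: 12 (steps 1–11 and 13; step 12 makes the coupling partner).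

Steps most likely to fail:

1. Step 5 (photocycloaddition). The excited ketone may decay by α-cleavage next to the silyloxy-bearing carbon, by γ-hydrogen abstraction from allylic C2, or by addition to the isopropenyl group faster than it closes the transannular oxetane, and facial selectivity relative to C7 may be modest. Fallback, from 10 back to 11: mCPBA should epoxidise the more electron-rich trisubstituted ring alkene to the trans-1,10-epoxide F1. Cp2TiCl (from Cp2TiCl2/Zn) should open it homolytically to the tertiary C10 radical, which adds across the ring to the titanium-activated C5 ketone (known Ti(III) epoxide–carbonyl radical cyclisation, chair–chair closure as in germacrene 1,10-epoxide cyclisations) to give the trans-decalin 1β,5α-diol F2. Selective mesylation of the secondary hydroxyl gives the 1β-mesylate F3, and KOtBu closes the oxetane by intramolecular Williamson displacement with inversion at C1, returning to 11.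

2. Step 10 (bromide opening). Backside attack at the neopentyl-type C1 of the silyl-oxetanium may be slow, so that desilylation, α-bromination of the ketone or cycloreversion of the oxetane take over. Fallback, from 15 back to 18: the exchange is run as an acylative ether cleavage and the tertiary oxygen is carried as an ester; this still relies on the same backside attack at C1 and changes the electrophile and the protecting logic, not the bond-forming event. Acetyl bromide with catalytic ZnBr2 (known acyl halide cleavage of cyclic ethers; the O-acyl oxetanium is the stronger electrophile and forms irreversibly) should give the 1β-bromo-5α-acetoxy 4-ketone F4. Wittig methylenation with Ph3P=CH2 (the ester is inert) gives the 5-O-acetate of 18, F5, and DIBAL-H at −78 °C removes the acetate to reach 18.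

3. Step 2 (double vinylation). Enolisation or dehydrochlorination of the tertiary α-chloro ketone, epoxide formation or ring contraction may compete with the 1,2-vinyl shift. Fallback, from 1 back to 9: conjugate reduction of 1 with L-Selectride and Michael addition of the enolate to phenyl vinyl sulfoxide gives the sulfoxide F6. Thermolysis in toluene (sulfoxide syn-elimination) gives the vinyl ketone F7, the C2 epimer of 5. Vinylmagnesium bromide with CeCl3 gives the divinyl carbinol F8, which under the conditions of step 3 gives 9, because the quaternary centre becomes sp2 in the oxy-Cope step.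

**Further compounds**

F1 | step 5 | trans-1,10-epoxide of 10 (5,6-epoxy-2-(TBSO)-6-methyl-9-(prop-1-en-2-yl)cyclodecan-1-one) | O=C1C(O[Si](C)(C)C(C)(C)C)CC[C@H]2O[C@]2(C)CC[C@@H](C(C)=C)C1
F2 | step 5 | 4-(TBSO)-15-nor-eudesm-11-ene-1β,5α-diol | C[C@@]12CC[C@@H](C(C)=C)C[C@@]1(O)C(O[Si](C)(C)C(C)(C)C)CC[C@H]2O
F3 | step 5 | 1β-methanesulfonate of F2 | C[C@@]12CC[C@@H](C(C)=C)C[C@@]1(O)C(O[Si](C)(C)C(C)(C)C)CC[C@H]2OS(C)(=O)=O
F4 | step 10 | 5α-acetoxy-1β-bromo-15-nor-eudesman-4-one with 7β-[(E)-1-(pinacolboryl)prop-1-en-2-yl] | C[C@@]12CC[C@@H](/C(C)=C/B4OC(C)(C)C(C)(C)O4)C[C@@]1(OC(C)=O)C(=O)CC[C@H]2Br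
F5 | step 10 | 5-O-acetate of 18 | C[C@@]12CC[C@@H](/C(C)=C/B4OC(C)(C)C(C)(C)O4)C[C@@]1(OC(C)=O)C(=C)CC[C@H]2Br
F6 | step 2 | (2R,5R)-2-methyl-2-[2-(phenylsulfinyl)ethyl]-5-(prop-1-en-2-yl)cyclohexan-1-one | O=C1[C@@](C)(CCS(=O)c2ccccc2)CC[C@@H](C(C)=C)C1
F7 | step 2 | (2R,5R)-2-ethenyl-2-methyl-5-(prop-1-en-2-yl)cyclohexan-1-one | O=C1[C@@](C)(C=C)CC[C@@H](C(C)=C)C1
F8 | step 2 | (1S,2R,5R)-1,2-diethenyl-2-methyl-5-(prop-1-en-2-yl)cyclohexan-1-ol | O[C@@]1(C=C)[C@@](C)(C=C)CC[C@@H](C(C)=C)C1
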